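All runs are simulated for an exercise; the scatter is artificial.

The ratio c(impurity)/c(free catalyst) in this flask is 16.0%. I carry it as the lost share, the part of the catalyst charged that the impurity takes if one impurity removes one free catalyst for good. The impurity is charged in the smaller amount (16 µM against 0.10 mM), so it is the limiting reagent of that loss, and 84.0% of the catalyst stays outside it.

| setting | zeta | alpha | flask |
|---|---|---|---|
| substrate | 0.034 M (fed, over 20 h) | 0.075 M (fed, over 20 h) | 0.050 M (fed, over 20 h) |
| reagent | 0.15 M | 0.15 M | 0.150 M |
| free catalyst | 0.10 mM | 0.10 mM | 0.10 mM |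
| impurity | 16 µM | 16 µM | 16 µM |
| added ligand | 79 µM | 79 µM | 79 µM |
| remark | run made earlier; the fed solution adds 0.10 times the starting volume | run made earlier; the fed solution adds 0.10 times the starting volume | the fed solution adds 0.10 times the starting volume |
| time |  |  | 20 h |

| run | time / h | substrate / % | intermediate / % | product / % |
|---|---|---|---|---|
| zeta | 1.50 | 5.9 | 1.4 | 0 |
| zeta | 4.00 | 12.2 | 7.1 | 0.1 |
| zeta | 8.00 | 18.1 | 20.5 | 1.3 |
| zeta | 12.0 | 24.2 | 33.9 | 2.5 |
| alpha | 3.00 | 10.6 | 4.8 | 0 |
| alpha | 6.00 | 16.5 | 14.1 | 0.3 |
| alpha | 10.0 | 21.8 | 27.3 | 1.6 |
| alpha | 12.0 | 24.5 | 34.7 | 2.0 |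

(scatter of a reading: 0.5 percentage points)

- the largest share of what was charged as substrate, at 20 h belongs to (substrate / product / intermediate)
- the largest share itself, whichever of these holds it, in percent of the substrate charged

- every charge counts on the volume at the start, and the solution that is fed holds the whole dose
- percentages count the whole charge, also what has not yet gone in

At the bench: substrate goes in steadily until 20 h. At 12.0 h the zeta and alpha runs read 33.9% and 34.7% intermediate, although their charges differ by a factor of 2.21, so this flask, charged between them, should follow the same percentages. Extending the last step of the zeta run to 20 h gives me 60.7% intermediate, which leaves 39.3% for substrate and product together, so intermediate should hold the largest share. Leave the charges alone: more impurity raises the lost share.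

The forecast says intermediate at 58%, less than my figure, on the ground that the flask “should follow the same curves”.

The flask gives intermediate at 62.5%.

    substrate + free catalyst → free catalyst + intermediate (k = 4100 M⁻¹ h⁻¹)
    free catalyst + impurity → spent catalyst (k = 8.00 × 10⁵ M⁻¹ h⁻¹)
    free catalyst ⇌ dormant form (K = 1.10, k = 0.0340 h⁻¹)
    reagent + free catalyst + intermediate → free catalyst + product (k = 1600 M⁻² h⁻¹)
    free catalyst + added ligand ⇌ idle complex (K = 28000 M⁻¹, k = 630 M⁻¹ h⁻¹)

At 20.0 h the flask holds 16.0% of its catalyst as spent catalyst, with impurity at 0% of its charge. Free catalyst, idle complex and dormant form together hold 84.0%, the 84.0% that the lost share leaves.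

In a neighbouring flask, the same flask with 6.4 × 10⁻⁵ M of impurity, the lost share comes to 64.0%. That flask computes to 64.0% spent catalyst, and substrate, at 57.4%, holds the largest share, ahead of intermediate at 41.4%.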